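## Structural features

The target is a diaryl ether of two benzene rings with no other ring. Ring A (C1–C6) carries the carboxyl group on C1, a methoxy group on C2, the (S)-1-hydroxy-3-methylbutyl chain on C3, hydrogens on C4 and C5 and the ether oxygen on C6. Ring B (C1'–C6') carries that oxygen on C1', a hydroxyl on C2', a methyl on C4' and a hydroxymethyl on C6'. The ether is crowded, because C1' is flanked on both sides and C6 by the carboxyl-bearing C1, and ring A has four different substituents on four neighbouring carbons. There is one stereocentre, the benzylic carbinol carbon on C3, so no two stereocentres are adjacent and the stereochemical task is a single enantioselective event. That carbinol is the most fragile site: with a methoxy group ortho and an aryloxy group para it can ionise under acid, which would cause racemisation, elimination or ether formation. The real difficulty is the regiocontrolled assembly of the 1,2,3,4-substituted ring A together with the hindered C6–O–C1' bond. The key step uses the ortho pair O–C6 / C1–CO2H with the methoxy group on C2 beyond C1: this is the pattern left when a C1≡C6 aryne, polarised by the C2 methoxy group, takes an oxygen nucleophile at C6 and a carbon electrophile at C1.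

## Logic of the disconnections

Working back from 26, the two O–Si bonds (benzylic carbinol oxygen and hydroxymethyl oxygen) are restored to give 25, and the O–CH2 acetal bond on the C2' oxygen is restored to give 23. These cuts do not simplify the skeleton; they are needed because every free O–H would act as a nucleophile or proton donor in the coupling. The forward demand is that no Brønsted acid meets the free benzylic carbinol, so the acetal is removed first, while both alcohols are still silylated, and buffered fluoride comes last.

In 23 the bonds O–C6 and C1–CO2H are cut together. They are ortho, so both can come from one C1≡C6 aryne; this avoids a metal-catalysed arylation of a doubly flanked phenol and brings in the carboxyl carbon as 19 at its final oxidation level. This is the largest gain of the route: 23 falls into 18, 11 and 19. The forward step must add oxygen at C6 and not C1, must carboxylate the C1 carbanion before anything protonates it, and must use 18 as a preformed salt in a medium without acidic hydrogens.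

In 11 the O–S bond is cut to give 10, the O–C(=O)N bond is re-formed to give 9, and the C1–Si bond is cut to give 7. The silicon/sulfonate pair is the latent triple bond, and C1 is the one ring carbon between two oxygen substituents, so a carbamate on the C6 oxygen can steer a metal there. 7 has only three ring substituents. Forward, lithiation at C1 must outrun deprotonation of the benzylic C–H and migration of the carbamoyl group, and the carbamate must later be removed without breaking the C1–Si bond.

7 is unmasked at its O–Si bond to 6; the C–H bond at the stereocentre is cut by going to ketone 5; 5 is traced through racemic 4 to 2 and 3 by cutting the bond between the carbinol carbon and the side-chain CH2. A ketone with an aryl flank and a CH2 flank suits catalyst-controlled hydride delivery, and the C–C cut is a plain carbonyl addition. The demand is that the carbamate of 2 survives 3, which rules out an N–H carbamate, and that the reduction gives the S alcohol.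

Cutting the O–C(=O)N bond of 2 gives 1. In 1 the hydroxyl is para and the methoxy group ortho to the formyl carbon, so the two oxygens are meta with the future C1 between them; the later lithiation depends on this relationship.

18 is taken back through its O–Si bond to 17, through the aldehyde oxidation level to 16, through the O–CH2 acetal bond to 14, through an O–CH3 bond to 13 and through the C6'–CHO bond to 12. 12 already has the C1' and C2' oxygens and the C4' methyl in place, and its hydroxyl has a single free ortho position. The methyl ether on the C2' oxygen cannot be kept, because at the end it could not be distinguished from the ring A methoxy group. It is exchanged for an acetal at the aldehyde stage, where the formyl group makes the two oxygens different. The forward steps must alkylate only the C2' oxygen (through 15) and silylate only the primary alcohol of 17.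

## Other disconnections considered

Alternative 1: Ring A itself is cut at C1–C2, C2–C3, C4–C5 and C5–C6. Four ring carbons come from the diazo enone A2 and two (C1, C6, with the ether oxygen attached) from the ring B ethynyl ether A3. Forward, irradiation of A2 causes loss of nitrogen with 1,2-shift of the alkenyl group (Wolff rearrangement), ketene–alkyne (2+2) addition to A3, four-electron ring opening, six-electron ring closure and tautomerisation to the phenol A1 (Danheiser benzannulation).
- In its favour: no C–O bond is made at a crowded aromatic carbon, the polarity of the ynol ether fixes the orientation, and the conditions are neutral.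
- Against it: A1 has neither the C2 methyl nor the C1 carboxyl, so O-methylation and a lithiation/carboxylation between two oxygens must follow, in the presence of the ring B acetal, which is itself a directing group. A3 is an aryl ethynyl ether of a hindered phenol, a sensitive compound class. A2 needs diazo transfer onto a chiral silyloxy enone.
- Comparison: each elementary event belongs to an established reaction class, which the coupling step of the chosen plan does not; on this point the alternative is the better one. On stereocontrol the two are equal, since both carry a preformed S carbinol. On structure and step economy the chosen plan is ahead: 23 already has the carboxyl in place, whereas A1 needs two further ring A operations and three unmaskings, and its carboxylation is the lithiation that the chosen plan keeps only in reserve.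

Alternative 2: Ring B is cut at C1'–C6' and C3'–C4'. The ring A aryloxyacetone A5 supplies C1', C2', C3' and the ether oxygen, and ethyl 2,4-dioxopentanoate A6 supplies C4', C5', C6', the methyl and the ester carbon. Forward, base brings about two aldol condensations and the dienone tautomerises to the phenol A4.
- In its favour: ring B comes from cheap acyclic carbon, the ether oxygen is attached by simple O-alkylation of a ring A phenol, and the C2' hydroxyl emerges free. On this last point the alternative is better than the chosen plan, which spends a demethylation and a selective re-protection on it.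
- Against it: A5 has two nucleophilic carbons and A6 two electrophilic carbonyls plus an acidic methylene of its own, and the reverse pairing would exchange the methyl and ester positions on ring B. The ketone enolate of A5 can also attack the neighbouring ring A ester in a five-membered Claisen-type closure. After the key step the ring B ester must be reduced beside the ring A ester, and the ring A partner still needs a carboxyl between two oxygens.
- Comparison: mechanistically this is ordinary carbonyl chemistry, but nothing in the substrates selects among the possible pairings, whereas in the chosen plan the methoxy group dictates the orientation. Step economy is about equal overall: shorter in ring B, longer after the key step (ester differentiation, hydrolysis of a hindered benzoate).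

Alternative 3: Ring A is cut at C4–C5 and C1–C6. The 2-pyrone A8 and the ethynyl ether A3 combine on heating in a (4+2) cycloaddition, and decarboxylative cycloreversion in the same operation gives the protected methyl ester A7.
- In its favour: all four ring A substituents, including the C1 ester and the C2 methoxy group, arrive in one step; the polarity is matched, the nucleophilic terminal carbon of A3 bonding to the pyrone carbon next to the ring oxygen and the oxygenated carbon bonding to the ester-bearing carbon. The reaction class is established, so on precedent it is better than the chosen plan, and in functional economy after the key step it is the equal of the chosen plan.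
- Against it: the 4-methoxy group of A8 donates into the diene and lowers its reactivity towards an electron-rich alkyne, so high temperatures are likely, which endangers A3 and the benzylic silyl ether. A8, with a branched stereodefined chain on its C5, has no obvious short synthesis. A7 is a 2,6-disubstituted methyl benzoate whose hydrolysis needs forcing or nucleophilic dealkylation conditions near labile benzylic positions.
- Comparison: the chosen plan reaches the same pattern from two commercial arenes by standard aromatic chemistry and installs the carboxyl as the free acid. Step economy is comparable at best for the alternative, because of A8.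

Key step: step 14

Remark: the ring A benzylic carbinol is assumed to be acid-labile and is therefore kept as a silyl ether from step 5 until the last step.

Step 1
Reactants: 1 4-hydroxy-2-methoxybenzaldehyde
Product: 2 4-formyl-3-methoxyphenyl N,N-diethylcarbamate
Conditions: Et2NCOCl, K2CO3, MeCN, reflux
Reagents that add atoms: N,N-diethylcarbamoyl chloride, CCN(CC)C(Cl)=O
Why: O-Carbamoylation of a phenoxide; the carbamate has no N–H, so it should survive the organomagnesium step, and it later steers lithiation to the carbon between the two ring oxygens.

Step 2
Reactants: 2 4-formyl-3-methoxyphenyl N,N-diethylcarbamate; 3 isobutylmagnesium bromide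
Product: 4 racemic 4-(1-hydroxy-3-methylbutyl)-3-methoxyphenyl N,N-diethylcarbamate
Conditions: THF, −78 to 0 °C; sat. aq NH4Cl
Reagents that add atoms: none
Why: Grignard addition to an aryl aldehyde, which is much faster than attack on a tertiary carbamate at low temperature; the stereocentre is formed racemic here and is set in steps 3 and 4.

Step 3
Reactants: 4 racemic 4-(1-hydroxy-3-methylbutyl)-3-methoxyphenyl N,N-diethylcarbamate
Product: 5 3-methoxy-4-(3-methylbutanoyl)phenyl N,N-diethylcarbamate
Conditions: Dess–Martin periodinane, CH2Cl2, 0 °C to rt
Reagents that add atoms: none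
Why: Dess–Martin oxidation of a secondary benzylic alcohol to the aryl ketone under near-neutral conditions that leave the carbamate alone.

Step 4
Reactants: 5 3-methoxy-4-(3-methylbutanoyl)phenyl N,N-diethylcarbamate
Product: 6 (S)-4-(1-hydroxy-3-methylbutyl)-3-methoxyphenyl N,N-diethylcarbamate
Conditions: (R)-2-methyl-CBS-oxazaborolidine [(R)-1-methyl-3,3-diphenyltetrahydro-1H,3H-pyrrolo[1,2-c][1,3,2]oxazaborole] (10 mol %), BH3·SMe2, THF, −20 °C; MeOH
Reagents that add atoms: none
Why: Corey–Bakshi–Shibata reduction; the aryl group is the large flank and the isobutyl CH2 the small one, so the (R)-catalyst should deliver hydride to the face that gives the S carbinol (priorities OH > aryl > CH2 > H), the only stereocentre of the target.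

Step 5
Reactants: 6 (S)-4-(1-hydroxy-3-methylbutyl)-3-methoxyphenyl N,N-diethylcarbamate
Product: 7 (S)-3-methoxy-4-[3-methyl-1-(triisopropylsilyloxy)butyl]phenyl N,N-diethylcarbamate
Conditions: TIPSOTf, 2,6-lutidine, CH2Cl2, 0 °C to rt
Reagents that add atoms: triisopropylsilyl triflate, CC(C)[Si](OS(=O)(=O)C(F)(F)F)(C(C)C)C(C)C
Why: Silylation of a hindered secondary alcohol with a silyl triflate and a non-nucleophilic base, with retention at carbon; the bulky group shields the benzylic C–H from base and the C–O bond from ionisation in the later steps.

Step 6
Reactants: 7 (S)-3-methoxy-4-[3-methyl-1-(triisopropylsilyloxy)butyl]phenyl N,N-diethylcarbamate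
Product: 9 (S)-3-methoxy-4-[3-methyl-1-(triisopropylsilyloxy)butyl]-2-(trimethylsilyl)phenyl N,N-diethylcarbamate, via aryllithium 8 (not isolated)
Conditions: s-BuLi, TMEDA, THF, −78 °C; then TMSCl, −78 °C to rt
Reagents that add atoms: chlorotrimethylsilane, C[Si](C)(C)Cl
Why: Directed ortho-metalation; the ring C–H between the carbamate oxygen and the methoxy group is acidified and pre-coordinated by both, so lithiation should occur there at −78 °C, below the temperature of the anionic ortho-Fries shift, and the aryllithium is silylated in place.

Step 7
Reactants: 9 (S)-3-methoxy-4-[3-methyl-1-(triisopropylsilyloxy)butyl]-2-(trimethylsilyl)phenyl N,N-diethylcarbamate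
Product: 10 (S)-3-methoxy-4-[3-methyl-1-(triisopropylsilyloxy)butyl]-2-(trimethylsilyl)phenol
Conditions: LiAlH4, THF, 0 to 50 °C; then H2O
Reagents that add atoms: none
Why: Reductive cleavage of an aryl carbamate by hydride attack at the carbonyl and loss of the phenoxide; aryl–silicon bonds and trialkylsilyl ethers are inert to LiAlH4, and the basic work-up avoids protodesilylation of the electron-rich arylsilane.

Step 8
Reactants: 10 (S)-3-methoxy-4-[3-methyl-1-(triisopropylsilyloxy)butyl]-2-(trimethylsilyl)phenol
Product: 11 (S)-3-methoxy-4-[3-methyl-1-(triisopropylsilyloxy)butyl]-2-(trimethylsilyl)phenyl triflate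
Conditions: Tf2O, pyridine, CH2Cl2, 0 °C
Reagents that add atoms: triflic anhydride, O=S(=O)(OS(=O)(=O)C(F)(F)F)C(F)(F)F
Why: O-Sulfonylation of a phenol; this completes the ortho-silyl aryl triflate, the standard latent form of an aryne, with silicon on C1 and the leaving group on C6.

Step 9
Reactants: 12 creosol (2-methoxy-4-methylphenol)
Product: 13 2-hydroxy-3-methoxy-5-methylbenzaldehyde
Conditions: MgCl2, Et3N, (CH2O)n, MeCN, reflux
Reagents that add atoms: paraformaldehyde (as formaldehyde), C=O
Why: Casnati–Skattebøl ortho-formylation mediated by MgCl2 and Et3N; the only free position ortho to the phenol oxygen is the future C6', the para position being blocked by the methyl group.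

Step 10
Reactants: 13 2-hydroxy-3-methoxy-5-methylbenzaldehyde
Product: 14 2,3-dihydroxy-5-methylbenzaldehyde
Conditions: BBr3, CH2Cl2, −78 to 0 °C; then H2O
Reagents that add atoms: none
Why: Lewis acid cleavage of an aryl methyl ether; the methyl group is removed now because at the end it could not be removed without touching the ring A methoxy group.

Step 11
Reactants: 14 2,3-dihydroxy-5-methylbenzaldehyde
Product: 16 2-hydroxy-3-(methoxymethoxy)-5-methylbenzaldehyde, via disodium dianion 15 (not isolated)
Conditions: NaH (2.2 equiv), DMSO, rt; then MOMCl (1.0 equiv)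
Reagents that add atoms: chloromethyl methyl ether, COCCl
Why: Regioselective O-alkylation of a catechol dianion; the oxide ortho to the formyl group is conjugated with and chelated to it, so the other oxide (the future C2' oxygen) is the stronger nucleophile and should take the single equivalent of electrophile.

Step 12
Reactants: 16 2-hydroxy-3-(methoxymethoxy)-5-methylbenzaldehyde
Product: 17 2-(hydroxymethyl)-6-(methoxymethoxy)-4-methylphenol
Conditions: NaBH4, MeOH, 0 °C
Reagents that add atoms: none
Why: Borohydride reduction of an aryl aldehyde; the acetal and the phenol are inert, and a neutral work-up avoids quinone methide formation from the ortho-hydroxybenzyl alcohol.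

Step 13
Reactants: 17 2-(hydroxymethyl)-6-(methoxymethoxy)-4-methylphenol
Product: 18 2-(methoxymethoxy)-4-methyl-6-[(triisopropylsilyloxy)methyl]phenol
Conditions: TIPSCl, imidazole, DMF, 0 °C to rt
Reagents that add atoms: chlorotriisopropylsilane, CC(C)[Si](Cl)(C(C)C)C(C)C
Why: Chemoselective silylation; the primary alcohol is unhindered while the phenol is flanked on both sides and hydrogen-bonded, so the bulky silyl chloride should react at the alcohol only.

Step 14
Reactants: 18 2-(methoxymethoxy)-4-methyl-6-[(triisopropylsilyloxy)methyl]phenol; 11 (S)-3-methoxy-4-[3-methyl-1-(triisopropylsilyloxy)butyl]-2-(trimethylsilyl)phenyl triflate; 19 carbon dioxide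
Product: 23 (S)-2-methoxy-6-{2-(methoxymethoxy)-4-methyl-6-[(triisopropylsilyloxy)methyl]phenoxy}-3-[3-methyl-1-(triisopropylsilyloxy)butyl]benzoic acid, via potassium phenoxide 20 (not isolated), via aryne 21 (not isolated), via arylpotassium 22 (not isolated)
Conditions: KH, THF, 0 °C; then 18-crown-6, KF, CO2 (1 atm), slow addition of 11, 0 °C to rt; cold 0.5 M HCl
Reagents that add atoms: none
Why: Proposed new method: fluoride from KF/18-crown-6 attacks the C1 silyl group of 11 and expels triflate from C6 to give aryne 21, whose triple bond is distorted by the inductively withdrawing C2 methoxy group so that C6 is the more electrophilic terminus; the oxygen of 20 therefore bonds to C6 and the negative charge arrives at C1, next to the methoxy-bearing carbon, as arylpotassium 22. Because 20 was made beforehand with KH and the medium is THF, 22 meets no O–H donor, no bicarbonate and no acidic solvent C–H, so dissolved 19 is the only electrophile within reach and C-carboxylation at C1 gives the potassium salt of 23. The closest known reaction types are the fluoride-triggered three-component couplings of arynes with amines or imines and carbon dioxide and the O-arylation of phenols by arynes; the new element is an anionic oxygen nucleophile in the first event. No ring is closed and no stereocentre is made; the S carbinol carbon is a silyl ether remote from the reacting atoms and should be untouched. Three selectivities are needed: oxygen must add at C6 and not C1, which the methoxy-induced distortion and the greater hindrance at C1 both favour; 22 must be carboxylated before it is protonated, which the proton-free medium and a standing atmosphere of 19 address; and free 20 must win the aryne against its own reversible carbonate, which slow addition of 11, the low nucleophilicity of a carbonate and the crowding of a 2,6-disubstituted aryl carbonate should secure. The bulky silyl ether on the ring B hydroxymethyl group is chosen so that silyl transfer to the neighbouring phenoxide oxygen, which would unmask a competing alkoxide, stays slow.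

Step 15
Reactants: 23 (S)-2-methoxy-6-{2-(methoxymethoxy)-4-methyl-6-[(triisopropylsilyloxy)methyl]phenoxy}-3-[3-methyl-1-(triisopropylsilyloxy)butyl]benzoic acid
Product: 25 (S)-6-{2-hydroxy-4-methyl-6-[(triisopropylsilyloxy)methyl]phenoxy}-2-methoxy-3-[3-methyl-1-(triisopropylsilyloxy)butyl]benzoic acid, via bis(trimethylsilyl) derivative 24 (not isolated)
Conditions: TMSOTf, 2,2'-bipyridyl, MeCN, 0 °C to rt; then H2O
Reagents that add atoms: none
Why: Cleavage of an aryl methoxymethyl ether by a silyl triflate–bipyridyl complex, which turns the acetal into an aryl trimethylsilyl ether (and the acid into its silyl ester) that water hydrolyses; no Brønsted acid is present, so the silylated benzylic C–O bond and the stereocentre should be safe.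

Step 16
Reactants: 25 (S)-6-{2-hydroxy-4-methyl-6-[(triisopropylsilyloxy)methyl]phenoxy}-2-methoxy-3-[3-methyl-1-(triisopropylsilyloxy)butyl]benzoic acid
Product: 26 (S)-6-[2-hydroxy-6-(hydroxymethyl)-4-methylphenoxy]-3-(1-hydroxy-3-methylbutyl)-2-methoxybenzoic acid
Conditions: Bu4NF (TBAF), AcOH, THF, rt to 40 °C
Reagents that add atoms: none
Why: Fluoride cleavage of both silicon–oxygen bonds, driven by the strength of the Si–F bond; acetic acid keeps the medium near neutral, and the C–O bond of the stereocentre is not broken, so the S configuration is retained.

Compound list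
1 | 4-hydroxy-2-methoxybenzaldehyde | COc1cc(O)ccc1C=O | starting material
2 | 4-formyl-3-methoxyphenyl N,N-diethylcarbamate | CCN(CC)C(=O)Oc1ccc(C=O)c(OC)c1 | intermediate
3 | isobutylmagnesium bromide | CC(C)C[Mg]Br | starting material
4 | racemic 4-(1-hydroxy-3-methylbutyl)-3-methoxyphenyl N,N-diethylcarbamate | CCN(CC)C(=O)Oc1ccc(C(O)CC(C)C)c(OC)c1 | intermediate
5 | 3-methoxy-4-(3-methylbutanoyl)phenyl N,N-diethylcarbamate | CCN(CC)C(=O)Oc1ccc(C(=O)CC(C)C)c(OC)c1 | intermediate
6 | (S)-4-(1-hydroxy-3-methylbutyl)-3-methoxyphenyl N,N-diethylcarbamate | CCN(CC)C(=O)Oc1ccc([C@@H](O)CC(C)C)c(OC)c1 | intermediate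
7 | (S)-3-methoxy-4-[3-methyl-1-(triisopropylsilyloxy)butyl]phenyl N,N-diethylcarbamate | CCN(CC)C(=O)Oc1ccc([C@@H](O[Si](C(C)C)(C(C)C)C(C)C)CC(C)C)c(OC)c1 | intermediate
8 | {6-(diethylcarbamoyloxy)-2-methoxy-3-[(S)-3-methyl-1-(triisopropylsilyloxy)butyl]phenyl}lithium | CCN(CC)C(=O)Oc1ccc([C@@H](O[Si](C(C)C)(C(C)C)C(C)C)CC(C)C)c(OC)c1[Li] | intermediate
9 | (S)-3-methoxy-4-[3-methyl-1-(triisopropylsilyloxy)butyl]-2-(trimethylsilyl)phenyl N,N-diethylcarbamate | CCN(CC)C(=O)Oc1ccc([C@@H](O[Si](C(C)C)(C(C)C)C(C)C)CC(C)C)c(OC)c1[Si](C)(C)C | intermediate
10 | (S)-3-methoxy-4-[3-methyl-1-(triisopropylsilyloxy)butyl]-2-(trimethylsilyl)phenol | Oc1ccc([C@@H](O[Si](C(C)C)(C(C)C)C(C)C)CC(C)C)c(OC)c1[Si](C)(C)C | intermediate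
11 | (S)-3-methoxy-4-[3-methyl-1-(triisopropylsilyloxy)butyl]-2-(trimethylsilyl)phenyl triflate | COc1c([Si](C)(C)C)c(OS(=O)(=O)C(F)(F)F)ccc1[C@@H](O[Si](C(C)C)(C(C)C)C(C)C)CC(C)C | intermediate
12 | creosol (2-methoxy-4-methylphenol) | Cc1ccc(O)c(OC)c1 | starting material
13 | 2-hydroxy-3-methoxy-5-methylbenzaldehyde | COc1cc(C)cc(C=O)c1O | intermediate
14 | 2,3-dihydroxy-5-methylbenzaldehyde | Cc1cc(O)c(O)c(C=O)c1 | intermediate
15 | disodium 3-formyl-5-methylbenzene-1,2-diolate | Cc1cc([O-])c([O-])c(C=O)c1.[Na+].[Na+] | intermediate
16 | 2-hydroxy-3-(methoxymethoxy)-5-methylbenzaldehyde | COCOc1cc(C)cc(C=O)c1O | intermediate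
17 | 2-(hydroxymethyl)-6-(methoxymethoxy)-4-methylphenol | COCOc1cc(C)cc(CO)c1O | intermediate
18 | 2-(methoxymethoxy)-4-methyl-6-[(triisopropylsilyloxy)methyl]phenol | Cc1cc(OCOC)c(O)c(CO[Si](C(C)C)(C(C)C)C(C)C)c1 | intermediate
19 | carbon dioxide | O=C=O | starting material
20 | potassium 2-(methoxymethoxy)-4-methyl-6-[(triisopropylsilyloxy)methyl]phenoxide | Cc1cc(OCOC)c([O-])c(CO[Si](C(C)C)(C(C)C)C(C)C)c1.[K+] | intermediate
21 | (S)-3-methoxy-4-[3-methyl-1-(triisopropylsilyloxy)butyl]benzyne (triple bond between C1 and C6 of ring A) | COC1=C([C@@H](O[Si](C(C)C)(C(C)C)C(C)C)CC(C)C)C=CC#C1 | intermediate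
22 | potassium (S)-2-methoxy-6-{2-(methoxymethoxy)-4-methyl-6-[(triisopropylsilyloxy)methyl]phenoxy}-3-[3-methyl-1-(triisopropylsilyloxy)butyl]benzen-1-ide | COc1c([C@@H](O[Si](C(C)C)(C(C)C)C(C)C)CC(C)C)ccc(Oc2c(OCOC)cc(C)cc2CO[Si](C(C)C)(C(C)C)C(C)C)[c-]1.[K+] | intermediate
23 | (S)-2-methoxy-6-{2-(methoxymethoxy)-4-methyl-6-[(triisopropylsilyloxy)methyl]phenoxy}-3-[3-methyl-1-(triisopropylsilyloxy)butyl]benzoic acid | COc1c([C@@H](O[Si](C(C)C)(C(C)C)C(C)C)CC(C)C)ccc(Oc2c(OCOC)cc(C)cc2CO[Si](C(C)C)(C(C)C)C(C)C)c1C(=O)O | intermediate
24 | trimethylsilyl (S)-2-methoxy-6-{4-methyl-6-[(triisopropylsilyloxy)methyl]-2-(trimethylsilyloxy)phenoxy}-3-[3-methyl-1-(triisopropylsilyloxy)butyl]benzoate | COc1c([C@@H](O[Si](C(C)C)(C(C)C)C(C)C)CC(C)C)ccc(Oc2c(O[Si](C)(C)C)cc(C)cc2CO[Si](C(C)C)(C(C)C)C(C)C)c1C(=O)O[Si](C)(C)C | intermediate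
25 | (S)-6-{2-hydroxy-4-methyl-6-[(triisopropylsilyloxy)methyl]phenoxy}-2-methoxy-3-[3-methyl-1-(triisopropylsilyloxy)butyl]benzoic acid | COc1c([C@@H](O[Si](C(C)C)(C(C)C)C(C)C)CC(C)C)ccc(Oc2c(O)cc(C)cc2CO[Si](C(C)C)(C(C)C)C(C)C)c1C(=O)O | intermediate
26 | (S)-6-[2-hydroxy-6-(hydroxymethyl)-4-methylphenoxy]-3-(1-hydroxy-3-methylbutyl)-2-methoxybenzoic acid | COc1c([C@@H](O)CC(C)C)ccc(Oc2c(O)cc(C)cc2CO)c1C(=O)O | target

Total step count: 16. Longest linear sequence: 11 steps (1 → 2 → 4 → 5 → 6 → 7 → 9 → 10 → 11 → 23 → 25 → 26; the ring B branch 12 → 18 is 5 steps).

Least certain steps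

Step 14 (key step).
- What may go wrong: premature protonation of the C1 carbanion, so that the ether forms without the carboxyl; sequestration of the phenoxide as its carbonate under the CO2 atmosphere; capture of the aryne by the carbonate oxygen followed by acyl migration; silyl transfer from the hydroxymethyl oxygen to the phenoxide oxygen.
- Why: the aryl anion is far more basic than anything else in the flask, and phenoxide and CO2 combine reversibly.
- Fallback (known chemistry, from 11 and 18 to 23): the two bonds are made one after the other. Free phenol 18 and 11 with CsF in MeCN at rt should undergo the ordinary aryne O-arylation, with the same C6 regiochemistry and protonation at C1, to give triisopropyl{[3-(methoxymethoxy)-2-{3-methoxy-4-[(S)-3-methyl-1-(triisopropylsilyloxy)butyl]phenoxy}-5-methylbenzyl]oxy}silane F1. Directed ortho-lithiation of F1 at C1, the only C–H between two ether oxygens (s-BuLi, TMEDA, THF, −78 °C), and a CO2 quench would then give 23. The ring B acetal is a competing director towards C3'–H, so the site of lithiation would have to be confirmed by a deuterium quench first.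

Step 6.
- What may go wrong: deprotonation at the benzylic C–H next to the silyloxy group with silyl migration from oxygen to carbon; carbamoyl migration (anionic ortho-Fries) if the temperature rises before silylation; incomplete silylation at the crowded carbon.
- Why: the benzylic hydrogen is activated by both the arene and the oxygen, and the lithiated position is flanked on both sides.
- Fallback (from 6 to 9): the silyl ether is left out during lithiation. 6 with 2.3 equiv of s-BuLi/TMEDA in THF at −78 °C first gives the lithium alkoxide, whose benzylic C–H is no longer acidic, and is then lithiated on the ring. Excess TMSCl gives (S)-3-methoxy-4-[3-methyl-1-(trimethylsilyloxy)butyl]-2-(trimethylsilyl)phenyl N,N-diethylcarbamate F2. K2CO3 in MeOH removes only the O-silyl group to give (S)-4-(1-hydroxy-3-methylbutyl)-3-methoxy-2-(trimethylsilyl)phenyl N,N-diethylcarbamate F3, and TIPSOTf/2,6-lutidine converts F3 into 9.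

Step 7.
- What may go wrong: slow hydride delivery to a carbamate carbonyl shielded by the neighbouring trimethylsilyl group, and loss of the aryl–silicon bond or of the silyl ether if the conditions are forced.
- Why: the carbonyl sits between a C-silyl group and the diethylamino group.
- Fallback (from 7 to 11): the carbamate is exchanged before the silyl group is introduced.
  - LiAlH4 on the unhindered 7 gives (S)-3-methoxy-4-[3-methyl-1-(triisopropylsilyloxy)butyl]phenol F4.
  - Isopropyl isocyanate with Et3N gives (S)-3-methoxy-4-[3-methyl-1-(triisopropylsilyloxy)butyl]phenyl N-isopropylcarbamate F5.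
  - N-Silylation in the flask (TMSOTf, TMEDA, Et2O), then n-BuLi/TMEDA at −78 °C and TMSCl, gives (S)-3-methoxy-4-[3-methyl-1-(triisopropylsilyloxy)butyl]-2-(trimethylsilyl)phenyl N-isopropylcarbamate F6.
  - DBU and Et2NH in MeCN at 40 °C remove this carbamate by base-induced elimination of the isocyanate, which needs no attack at the shielded carbonyl, and PhNTf2 added to the same flask gives 11.

Step 11.
- What may go wrong: loss of regiocontrol in the alkylation (reaction at the oxide next to the formyl group, or double alkylation).
- Why: the selectivity rests only on the difference in nucleophilicity of the two oxides of 15.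
- Fallback (from 14 to 16): both hydroxyls are alkylated with excess MOMCl and iPr2NEt in CH2Cl2 to give 2,3-bis(methoxymethoxy)-5-methylbenzaldehyde F7. The acetal ortho to the formyl group, activated by the neighbouring carbonyl, is then removed selectively with dilute HCl in MeOH at rt to give 16.

Step 15.
- What may go wrong: ionisation of the silylated benzylic C–O bond of ring A under the Lewis acidic silyl triflate (loss of configuration, elimination), or incomplete acetal cleavage at the crowded C2' oxygen.
- Why: the benzylic carbon is activated by an ortho-methoxy and a para-aryloxy group.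
- Fallback (from 14 to 25): the acetal is replaced by an allyl ether, which is removed without any acid.
  - Dianion alkylation of 14 as in step 11, but with allyl bromide, gives 3-(allyloxy)-2-hydroxy-5-methylbenzaldehyde F8.
  - NaBH4 gives 2-(allyloxy)-6-(hydroxymethyl)-4-methylphenol F9.
  - TIPSCl/imidazole gives 2-(allyloxy)-4-methyl-6-[(triisopropylsilyloxy)methyl]phenol F10.
  - Coupling with 11 and 19 under the conditions of step 14 gives (S)-6-{2-(allyloxy)-4-methyl-6-[(triisopropylsilyloxy)methyl]phenoxy}-2-methoxy-3-[3-methyl-1-(triisopropylsilyloxy)butyl]benzoic acid F11.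
  - Pd(PPh3)4 with morpholine in THF at rt transfers the allyl group to the amine and gives 25.

Further compounds
F1 | step 14 | triisopropyl{[3-(methoxymethoxy)-2-{3-methoxy-4-[(S)-3-methyl-1-(triisopropylsilyloxy)butyl]phenoxy}-5-methylbenzyl]oxy}silane | COc1cc(Oc2c(OCOC)cc(C)cc2CO[Si](C(C)C)(C(C)C)C(C)C)ccc1[C@@H](O[Si](C(C)C)(C(C)C)C(C)C)CC(C)C
F2 | step 6 | (S)-3-methoxy-4-[3-methyl-1-(trimethylsilyloxy)butyl]-2-(trimethylsilyl)phenyl N,N-diethylcarbamate | CCN(CC)C(=O)Oc1ccc([C@@H](O[Si](C)(C)C)CC(C)C)c(OC)c1[Si](C)(C)C
F3 | step 6 | (S)-4-(1-hydroxy-3-methylbutyl)-3-methoxy-2-(trimethylsilyl)phenyl N,N-diethylcarbamate | CCN(CC)C(=O)Oc1ccc([C@@H](O)CC(C)C)c(OC)c1[Si](C)(C)C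
F4 | step 7 | (S)-3-methoxy-4-[3-methyl-1-(triisopropylsilyloxy)butyl]phenol | Oc1ccc([C@@H](O[Si](C(C)C)(C(C)C)C(C)C)CC(C)C)c(OC)c1
F5 | step 7 | (S)-3-methoxy-4-[3-methyl-1-(triisopropylsilyloxy)butyl]phenyl N-isopropylcarbamate | CC(C)NC(=O)Oc1ccc([C@@H](O[Si](C(C)C)(C(C)C)C(C)C)CC(C)C)c(OC)c1
F6 | step 7 | (S)-3-methoxy-4-[3-methyl-1-(triisopropylsilyloxy)butyl]-2-(trimethylsilyl)phenyl N-isopropylcarbamate | CC(C)NC(=O)Oc1ccc([C@@H](O[Si](C(C)C)(C(C)C)C(C)C)CC(C)C)c(OC)c1[Si](C)(C)C
F7 | step 11 | 2,3-bis(methoxymethoxy)-5-methylbenzaldehyde | COCOc1cc(C)cc(C=O)c1OCOC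
F8 | step 15 | 3-(allyloxy)-2-hydroxy-5-methylbenzaldehyde | C=CCOc1cc(C)cc(C=O)c1O
F9 | step 15 | 2-(allyloxy)-6-(hydroxymethyl)-4-methylphenol | C=CCOc1cc(C)cc(CO)c1O
F10 | step 15 | 2-(allyloxy)-4-methyl-6-[(triisopropylsilyloxy)methyl]phenol | C=CCOc1cc(C)cc(CO[Si](C(C)C)(C(C)C)C(C)C)c1O
F11 | step 15 | (S)-6-{2-(allyloxy)-4-methyl-6-[(triisopropylsilyloxy)methyl]phenoxy}-2-methoxy-3-[3-methyl-1-(triisopropylsilyloxy)butyl]benzoic acid | COc1c([C@@H](O[Si](C(C)C)(C(C)C)C(C)C)CC(C)C)ccc(Oc2c(OCC=C)cc(C)cc2CO[Si](C(C)C)(C(C)C)C(C)C)c1C(=O)O
A1 | alternative 1 | (S)-5-{2-(methoxymethoxy)-4-methyl-6-[(tert-butyldimethylsilyloxy)methyl]phenoxy}-2-[1-(tert-butyldimethylsilyloxy)-3-methylbutyl]phenol | Oc1cc(Oc2c(OCOC)cc(C)cc2CO[Si](C)(C)C(C)(C)C)ccc1[C@@H](O[Si](C)(C)C(C)(C)C)CC(C)C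
A2 | alternative 1 | (S,E)-5-(tert-butyldimethylsilyloxy)-1-diazo-7-methyloct-3-en-2-one | [N-]=[N+]=CC(=O)/C=C/[C@@H](O[Si](C)(C)C(C)(C)C)CC(C)C
A3 | alternative 1 | tert-butyl{[2-(ethynyloxy)-3-(methoxymethoxy)-5-methylbenzyl]oxy}dimethylsilane | C#COc1c(OCOC)cc(C)cc1CO[Si](C)(C)C(C)(C)C
A4 | alternative 2 | ethyl (S)-3-hydroxy-2-{3-methoxy-2-(methoxycarbonyl)-4-[1-(tert-butyldimethylsilyloxy)-3-methylbutyl]phenoxy}-5-methylbenzoate | COC(=O)c1c(OC)c([C@@H](O[Si](C)(C)C(C)(C)C)CC(C)C)ccc1Oc1c(O)cc(C)cc1C(=O)OCC
A5 | alternative 2 | methyl (S)-3-[1-(tert-butyldimethylsilyloxy)-3-methylbutyl]-2-methoxy-6-(2-oxopropoxy)benzoate | COC(=O)c1c(OC)c([C@@H](O[Si](C)(C)C(C)(C)C)CC(C)C)ccc1OCC(C)=O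
A6 | alternative 2 | ethyl 2,4-dioxopentanoate | CCOC(=O)C(=O)CC(C)=O
A7 | alternative 3 | methyl (S)-3-[1-(tert-butyldimethylsilyloxy)-3-methylbutyl]-2-methoxy-6-{2-(methoxymethoxy)-4-methyl-6-[(tert-butyldimethylsilyloxy)methyl]phenoxy}benzoate | COC(=O)c1c(OC)c([C@@H](O[Si](C)(C)C(C)(C)C)CC(C)C)ccc1Oc1c(OCOC)cc(C)cc1CO[Si](C)(C)C(C)(C)C
A8 | alternative 3 | methyl (S)-5-[1-(tert-butyldimethylsilyloxy)-3-methylbutyl]-4-methoxy-2-oxo-2H-pyran-3-carboxylate | COC(=O)C1=C(OC)C([C@@H](O[Si](C)(C)C(C)(C)C)CC(C)C)=COC1=O
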